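Keep one balance in view: starting material, dormant form, the intermediates, target and quenched substrate together add up to the charge, and each unit of protic impurity that reacts moves one unit of that charge into quenched substrate.

    starting material ⇌ dormant form (K1 = 20, k1 = 0.00742 s⁻¹)
    intermediate B → target (k2 = 0.0117 s⁻¹)
    starting material ⇌ intermediate A (K3 = 0.74, k3 = 0.0576 s⁻¹)
    starting material → target (k4 = 2.67 × 10⁻⁴ s⁻¹)
    starting material + protic impurity → quenched substrate (k5 = 0.187 L mol⁻¹ s⁻¹)
    intermediate C → target (k6 = 0.00427 s⁻¹)
    starting material ⇌ intermediate B (K7 = 0.47, k7 = 7.62 × 10⁻⁴ s⁻¹)
    intermediate A → intermediate C (k8 = 1.90 × 10⁻⁴ s⁻¹)

in all of them: starting material 0.50 M; time 8.0 min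

| run | protic impurity |
|---|---|
| north-west | 3.00 mM |
| north-east | 10.0 mM |
| north | 30.0 mM |

- "hardly changes" means that all values lie within two and a half points (for a concentration: within two and a half percent of the largest)
- run time (north-west): 8.0 min

1. amount of target at the end, in percent of the starting material charged for north-west, north-east, north, in this order
2. how that number moves from the first to the last of them (rises, then falls / falls, then rises / hardly changes / falls all the way / rises all the way)

Reckon first with the toll, the fraction of the charge that the protic impurity can take, which is its own charge over the charge of starting material 6.00 %. That is the value for north; north-west has 0.600 % and north-east 2.00 %.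

Now climb the ladder of times, fastest first, on north-west; the other two flasks hold the same starting material. Starting material and intermediate A relax in 0.0853 min, so treat them as one pool. Next comes the protic impurity: with starting material held at its charge, a pseudo-first-order picture, its half-life is 0.124 min. It is the limiting reagent of its step in each flask, so expect it to collect its full toll early in the run. Dormant form follows: its step by itself relaxes in 1.48 min, and its equilibrium share among starting material, intermediate A, intermediate B and itself is 90.0 %. Further up, the direct step to target has a half-life of 43 min.

Apart from the quench, each step is first order, so once the toll is paid, target should scale with the surviving fraction, one minus the toll. North should therefore give 0.946 of what north-west gives. Take what dormant form leaves, 10.00 %, as a rough scale for target. The drop from north-west to north is then 0.54 percentage points, so commit to a nearly flat row. This rough scale is as far as the reckoning goes; it gives no yield for each flask.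

The forecast does: 11 %, 10.8 % and 10.4 %, with the shape hardly changes, on the ground that "The dormant form soaks up most of the substrate within a few minutes".

The flasks give 10.9 %, 10.8 % and 10.4 %, so the row hardly changes, as the forecast said. At 8.00 min, north holds 6.00 % quenched substrate, matching its toll, with 0.0054 % of its protic impurity left. North already held 6.00 % quenched substrate at 4.00 min. Scale north-west's target by the surviving fractions: north-east comes to 10.7 % against its 10.8 %, and north comes to 10.3 % against its 10.4 %.

(Its constants were set for the occasion; the result is computed.)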